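**Plan**

- Retrosynthesis: the C10 acetate and the 8Z alkene go back to a C8≡C9 propargylic alcohol. The resorcinol ring (OH on C1 and C3, chain on C5, side chain counted from the aryl-bearing carbon) is cut at ring bonds C4–C5 and C6–C1 after a CO2Me group is placed on C6.
- Enabling feature: the ring has oxygen on C1 and C3, the chain on C5 and only hydrogen on C2, C4 and C6. That is the pattern left when a cyclohexa-1,3-diene with silyloxy groups on C1 and C3 exchanges its CH2–CH2 bridge for an alk-2-ynoate whose β-carbon carries the chain.
- Forward, chain first: silyl-protected (R)-oct-1-yn-3-ol is alkylated at its alkyne carbon with 1,7-dibromoheptane (forms chain C7–C8), the bromide is displaced by acetylide, and the new terminal alkyne is methoxycarbonylated.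
- The only ring comes next: Diels–Alder addition of 1,3-bis(trimethylsilyloxy)cyclohexa-1,3-diene (two steps from cyclohexane-1,3-dione) to the ynoate, then loss of ethylene. The end-game is desilylation, saponification–decarboxylation, Lindlar reduction, peracetylation and selective aryl deacetylation.
- Stereochemistry: C10 (R) is bought with (R)-oct-1-yn-3-ol and no later step breaks a bond at that carbon. The 8Z geometry comes from syn semihydrogenation of the C8≡C9 alkyne.

Key step: step 7

Assumption: (R)-oct-1-yn-3-ol is taken as a purchasable, enantiopure material; the descriptor stays R in every intermediate because oxygen > alkynyl (or alkenyl) carbon > pentyl at that carbon.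

**Route**

Step 1
Reactants: 1 (R)-oct-1-yn-3-ol
Product: 2 (R)-tert-butyldimethyl(oct-1-yn-3-yloxy)silane
Conditions: TBSCl, imidazole, DMF, 0 °C → rt
Reagents that add atoms: tert-butyldimethylsilyl chloride, CC(C)(C)[Si](C)(C)Cl
Why: Imidazole-promoted O-silylation of a secondary alcohol is routine, breaks no bond at the carbinol carbon (R retained) and masks the hydroxyl against the organolithium steps that follow.

Step 2
Reactants: 2 (R)-tert-butyldimethyl(oct-1-yn-3-yloxy)silane; 3 1,7-dibromoheptane
Product: 5 (R)-[(15-bromopentadec-7-yn-6-yl)oxy](tert-butyl)dimethylsilane, via lithium acetylide 4 (not isolated)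
Conditions: n-BuLi, THF, −78 → 0 °C; then 3 (4 equiv), DMPU, 0 °C → rt
Reagents that add atoms: none
Why: SN2 alkylation of a lithium acetylide by a primary bromide in a dipolar cosolvent is standard, and the fourfold excess of the symmetric dibromide should hold the reaction at monoalkylation.

Step 3
Reactants: 5 (R)-[(15-bromopentadec-7-yn-6-yl)oxy](tert-butyl)dimethylsilane
Product: 6 (R)-tert-butyl(heptadeca-1,10-diyn-12-yloxy)dimethylsilane
Conditions: LiC≡CH·H2NCH2CH2NH2, DMSO, 10 °C → rt
Reagents that add atoms: lithium acetylide–ethylenediamine complex, [Li+].[C-]#C.NCCN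
Why: Lithium acetylide–ethylenediamine in DMSO displaces primary bromides by SN2 and is too weak a base to isomerize the internal alkyne or attack the silyl ether.

Step 4
Reactants: 6 (R)-tert-butyl(heptadeca-1,10-diyn-12-yloxy)dimethylsilane; 7 methyl chloroformate
Product: 9 methyl (R)-13-(tert-butyldimethylsilyloxy)octadeca-2,11-diynoate, via lithium acetylide 8 (not isolated)
Conditions: n-BuLi (1.0 equiv), THF, −78 °C; then ClCO2Me, −78 → 0 °C
Reagents that add atoms: none
Why: The terminal alkyne C–H is the only acidic site, and acylation of the resulting acetylide with a chloroformate is the standard entry to alk-2-ynoates.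

Step 5
Reactants: 10 cyclohexane-1,3-dione
Product: 11 3-(trimethylsilyloxy)cyclohex-2-en-1-one
Conditions: TMSCl, Et3N, THF, 0 °C → rt; filtration under Ar, distillation
Reagents that add atoms: chlorotrimethylsilane, C[Si](C)(C)Cl
Why: The enolized 1,3-dione is O-silylated by TMSCl/Et3N to the vinylogous silyl ester, a standard silyl enol ether formation.

Step 6
Reactants: 11 3-(trimethylsilyloxy)cyclohex-2-en-1-one
Product: 13 1,3-bis(trimethylsilyloxy)cyclohexa-1,3-diene, via lithium dienolate 12 (not isolated)
Conditions: LDA, THF, −78 °C; then TMSCl, −78 °C → rt; pentane, filtration, bulb-to-bulb distillation (no aqueous work-up)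
Reagents that add atoms: chlorotrimethylsilane, C[Si](C)(C)Cl
Why: Kinetic deprotonation of a 3-oxygenated cyclohexenone by LDA takes the α′ proton (C6), and O-silylation of the cross-conjugated dienolate should give the 1,3-bis(silyloxy) diene, which is kept strictly anhydrous.

Step 7
Reactants: 9 methyl (R)-13-(tert-butyldimethylsilyloxy)octadeca-2,11-diynoate; 13 1,3-bis(trimethylsilyloxy)cyclohexa-1,3-diene
Product: 15 methyl 6-[(10R)-10-(tert-butyldimethylsilyloxy)pentadec-8-yn-1-yl]-2,4-bis(trimethylsilyloxy)benzoate, via bicyclo[2.2.2]octadiene cycloadduct 14 (not isolated)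
Conditions: 13 (2.5 equiv), neat, sealed tube, Ar, 150 °C then 180 °C; excess 13 removed in vacuo, crude 15 carried on
Reagents that add atoms: none
Why: The doubly donor-substituted diene 13 and the ester-activated alkyne of 9 should combine in a concerted, asynchronous, normal-demand [4+2] cycloaddition in which the unsubstituted diene terminus C4 bonds to the ynoate β-carbon and the silyloxy-bearing terminus C1 to the α-carbon, after which adduct 14 loses its saturated two-carbon bridge as ethylene by an irreversible, aromatization-driven retro-[4+2]. The closest known reaction type is the Alder–Rickert benzannulation of 1,3-dioxygenated cyclohexa-1,3-dienes with acetylenic esters, which gives β-resorcylates. The six-membered ring closes by intermolecular suprafacial cycloaddition that makes both new ring bonds (benzoate C1–C2 and C5–C6) in one event, so no cyclization mode has to be selected. The two bridgehead stereocentres of 14 form without control and vanish on aromatization, while the remote silyloxy-bearing carbon is not touched under neutral thermal conditions. The step needs regioselectivity (ester between an oxygen and the chain, chain meta to both oxygens) and chemoselectivity for the 2-yne over the 11-yne; the first follows from the matched polarization of diene and ynoate, the second from ester activation of the 2-yne against the unactivated, sterically shielded internal alkyne.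

Step 8
Reactants: 15 methyl 6-[(10R)-10-(tert-butyldimethylsilyloxy)pentadec-8-yn-1-yl]-2,4-bis(trimethylsilyloxy)benzoate
Product: 16 methyl 2,4-dihydroxy-6-[(10R)-10-hydroxypentadec-8-yn-1-yl]benzoate
Conditions: HCl (1% in MeOH), rt
Reagents that add atoms: none
Why: Acid-catalysed methanolysis cleaves the labile aryl trimethylsilyl ethers at once and the secondary tert-butyldimethylsilyl ether more slowly, at silicon and not at C10, so ester, alkyne and configuration should be unchanged.

Step 9
Reactants: 16 methyl 2,4-dihydroxy-6-[(10R)-10-hydroxypentadec-8-yn-1-yl]benzoate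
Product: 18 5-[(10R)-10-hydroxypentadec-8-yn-1-yl]benzene-1,3-diol, via resorcylic acid 17 (not isolated)
Conditions: KOH, MeOH/H2O (degassed), reflux, Ar; then aq. HCl to pH 1, 70 °C
Reagents that add atoms: none
Why: Saponification of the salicylate-type ester followed by acid-induced decarboxylation (ipso-protonation at the carbon ortho and para to the two hydroxyls, then loss of CO2) is the classical conversion of β-resorcylates into 5-alkylresorcinols, and a dialkyl propargylic alcohol should tolerate both stages.

Step 10
Reactants: 18 5-[(10R)-10-hydroxypentadec-8-yn-1-yl]benzene-1,3-diol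
Product: 19 5-[(8Z,10R)-10-hydroxypentadec-8-en-1-yl]benzene-1,3-diol
Conditions: H2 (1 atm), Pd/CaCO3 poisoned with Pb(OAc)2 (Lindlar catalyst), quinoline, EtOAc, rt, stopped at one equivalent of H2
Reagents that add atoms: none
Why: Lindlar semihydrogenation delivers both hydrogens syn from the poisoned palladium surface, which sets the 8Z geometry, and lead/quinoline poisoning should stop the reduction at the alkene without affecting C10.

Step 11
Reactants: 19 5-[(8Z,10R)-10-hydroxypentadec-8-en-1-yl]benzene-1,3-diol
Product: 20 5-[(8Z,10R)-10-acetoxypentadec-8-en-1-yl]-1,3-phenylene diacetate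
Conditions: Ac2O, pyridine, DMAP (cat.), CH2Cl2, 0 °C → rt
Reagents that add atoms: acetic anhydride, CC(=O)OC(C)=O
Why: DMAP-catalysed acylation esterifies all three hydroxyls at oxygen, so the allylic stereocentre and the alkene geometry should be retained.

Step 12
Reactants: 20 5-[(8Z,10R)-10-acetoxypentadec-8-en-1-yl]-1,3-phenylene diacetate
Product: 21 (8Z,10R)-1-(3,5-dihydroxyphenyl)pentadec-8-en-10-yl acetate (CNP0315732.1)
Conditions: pyrrolidine (2.2 equiv), CH2Cl2, 0 °C
Reagents that add atoms: none
Why: Aryl acetates are activated esters (phenoxide leaving group) and undergo aminolysis by pyrrolidine far faster than the hindered secondary alkyl acetate, so chemoselective deacetylation should free the two phenols and leave the C10 acetate.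

**Compound list**

1 | (R)-oct-1-yn-3-ol | CCCCC[C@H](C#C)O | starting material
2 | (R)-tert-butyldimethyl(oct-1-yn-3-yloxy)silane | CCCCC[C@H](C#C)O[Si](C)(C)C(C)(C)C | intermediate
3 | 1,7-dibromoheptane | BrCCCCCCCBr | starting material
4 | [(3R)-3-(tert-butyldimethylsilyloxy)oct-1-yn-1-yl]lithium | CCCCC[C@H](C#C[Li])O[Si](C)(C)C(C)(C)C | intermediate
5 | (R)-[(15-bromopentadec-7-yn-6-yl)oxy](tert-butyl)dimethylsilane | CCCCC[C@H](C#CCCCCCCCBr)O[Si](C)(C)C(C)(C)C | intermediate
6 | (R)-tert-butyl(heptadeca-1,10-diyn-12-yloxy)dimethylsilane | CCCCC[C@H](C#CCCCCCCCC#C)O[Si](C)(C)C(C)(C)C | intermediate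
7 | methyl chloroformate | COC(Cl)=O | starting material
8 | [(12R)-12-(tert-butyldimethylsilyloxy)heptadeca-1,10-diyn-1-yl]lithium | CCCCC[C@H](C#CCCCCCCCC#C[Li])O[Si](C)(C)C(C)(C)C | intermediate
9 | methyl (R)-13-(tert-butyldimethylsilyloxy)octadeca-2,11-diynoate | CCCCC[C@H](C#CCCCCCCCC#CC(=O)OC)O[Si](C)(C)C(C)(C)C | intermediate
10 | cyclohexane-1,3-dione | O=C1CCCC(=O)C1 | starting material
11 | 3-(trimethylsilyloxy)cyclohex-2-en-1-one | C[Si](C)(C)OC1=CC(=O)CCC1 | intermediate
12 | lithium 5-(trimethylsilyloxy)cyclohexa-1,5-dien-1-olate | [Li]OC1=CCCC(O[Si](C)(C)C)=C1 | intermediate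
13 | 1,3-bis(trimethylsilyloxy)cyclohexa-1,3-diene | C[Si](C)(C)OC1=CC(O[Si](C)(C)C)=CCC1 | intermediate
14 | methyl 3-[(10R)-10-(tert-butyldimethylsilyloxy)pentadec-8-yn-1-yl]-1,5-bis(trimethylsilyloxy)bicyclo[2.2.2]octa-2,5-diene-2-carboxylate (both bridgehead diastereomers) | CCCCC[C@H](C#CCCCCCCCC1=C(C(=O)OC)C2(O[Si](C)(C)C)CCC1C(O[Si](C)(C)C)=C2)O[Si](C)(C)C(C)(C)C | intermediate
15 | methyl 6-[(10R)-10-(tert-butyldimethylsilyloxy)pentadec-8-yn-1-yl]-2,4-bis(trimethylsilyloxy)benzoate | CCCCC[C@H](C#CCCCCCCCc1cc(O[Si](C)(C)C)cc(O[Si](C)(C)C)c1C(=O)OC)O[Si](C)(C)C(C)(C)C | intermediate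
16 | methyl 2,4-dihydroxy-6-[(10R)-10-hydroxypentadec-8-yn-1-yl]benzoate | CCCCC[C@H](C#CCCCCCCCc1cc(O)cc(O)c1C(=O)OC)O | intermediate
17 | 2,4-dihydroxy-6-[(10R)-10-hydroxypentadec-8-yn-1-yl]benzoic acid | CCCCC[C@H](C#CCCCCCCCc1cc(O)cc(O)c1C(=O)O)O | intermediate
18 | 5-[(10R)-10-hydroxypentadec-8-yn-1-yl]benzene-1,3-diol | CCCCC[C@H](C#CCCCCCCCc1cc(O)cc(O)c1)O | intermediate
19 | 5-[(8Z,10R)-10-hydroxypentadec-8-en-1-yl]benzene-1,3-diol | CCCCC[C@H](/C=C\CCCCCCCc1cc(O)cc(O)c1)O | intermediate
20 | 5-[(8Z,10R)-10-acetoxypentadec-8-en-1-yl]-1,3-phenylene diacetate | CCCCC[C@H](/C=C\CCCCCCCc1cc(OC(C)=O)cc(OC(C)=O)c1)OC(C)=O | intermediate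
21 | (8Z,10R)-1-(3,5-dihydroxyphenyl)pentadec-8-en-10-yl acetate | CCCCC[C@H](/C=C\CCCCCCCc1cc(O)cc(O)c1)OC(C)=O | target

**Step count and risks**

Total step count: 12.
Longest linear sequence: 10 steps (steps 1–4 and 7–12); the diene branch (steps 5–6) joins at step 7.

Steps most likely to fail:

1. Step 7. The singly activated, β-alkyl ynoate may add too slowly, so that the moisture- and heat-sensitive diene is lost to desilylation, self-reaction or dehydrogenation before cycloaddition, or ethylene extrusion may stall at the bicyclic stage. The fallback gives up ring construction and attaches a preformed, silyl-protected resorcinol by Negishi sp3–sp2 coupling; it sets out from bromide 5 and returns at alkynyl triol 18. Purchased 5-bromobenzene-1,3-diol is bis-silylated (TBSCl, imidazole, DMF) to 1-bromo-3,5-bis(tert-butyldimethylsilyloxy)benzene F1. Bromide 5 is converted with zinc dust and LiCl in THF into [(10R)-10-(tert-butyldimethylsilyloxy)pentadec-8-yn-1-yl]zinc bromide F2. F2 is coupled with F1 under Pd(OAc)2/SPhos catalysis in THF to give 1,3-bis(tert-butyldimethylsilyloxy)-5-[(10R)-10-(tert-butyldimethylsilyloxy)pentadec-8-yn-1-yl]benzene F3. TBAF in THF then removes all three silyl groups and should deliver 18, from which steps 10–12 follow unchanged.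

2. Step 2. Substitution at both ends of the dibromide, or competing E2 elimination under the basic conditions, may erode the monoalkylated bromide. The fallback replaces statistical monoalkylation by a chemoselective one; it sets out from silyl ether 2 and returns at diyne 6. Acetylide 4, generated from 2 as before, is alkylated with purchased 1-bromo-7-chloroheptane, which should react only at its C–Br end, to give (R)-tert-butyl[(15-chloropentadec-7-yn-6-yl)oxy]dimethylsilane F4. The primary chloride of F4 is then displaced with lithium acetylide–ethylenediamine in DMSO (rt to 40 °C) to give 6.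

3. Step 10. Over-reduction to the saturated chain, incomplete uptake of hydrogen, or catalyst-mediated Z-to-E isomerization would give mixtures that are hard to separate. The fallback replaces catalytic hydrogenation by a hydroxyl-assisted electron-transfer reduction that cannot attack an isolated alkene; it sets out from alkynyl triol 18 and returns at Z-allylic alcohol 19. Compound 18 is heated with activated zinc (Zn dust, BrCH2CH2Br, CuBr, LiBr) in refluxing EtOH; propargylic alcohols are reduced under these conditions to Z-allylic alcohols and the reaction stops there. No new compound is made on this path.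

**Further compounds**

F1 | step 7 | 1-bromo-3,5-bis(tert-butyldimethylsilyloxy)benzene | Brc1cc(O[Si](C)(C)C(C)(C)C)cc(O[Si](C)(C)C(C)(C)C)c1
F2 | step 7 | [(10R)-10-(tert-butyldimethylsilyloxy)pentadec-8-yn-1-yl]zinc bromide | CCCCC[C@H](C#CCCCCCCC[Zn]Br)O[Si](C)(C)C(C)(C)C
F3 | step 7 | 1,3-bis(tert-butyldimethylsilyloxy)-5-[(10R)-10-(tert-butyldimethylsilyloxy)pentadec-8-yn-1-yl]benzene | CCCCC[C@H](C#CCCCCCCCc1cc(O[Si](C)(C)C(C)(C)C)cc(O[Si](C)(C)C(C)(C)C)c1)O[Si](C)(C)C(C)(C)C
F4 | step 2 | (R)-tert-butyl[(15-chloropentadec-7-yn-6-yl)oxy]dimethylsilane | CCCCC[C@H](C#CCCCCCCCCl)O[Si](C)(C)C(C)(C)C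
F0 | step 10 | none | none
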